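(The rate constants were set for the occasion; the rest is arithmetic.)

You have 12 min of stirring, and the flask holds shorter clocks that you can set side by side before any run.

    reagent in the reaction phase ⇌ reagent in the second phase, rate k1*([reagent in the reaction phase] - [reagent in the second phase]/K1) per volume of the first phase (K1 = 5.00, k1 = 0.923 min⁻¹)
    substrate + reagent in the reaction phase → target (k2 = 6.51 M⁻¹ min⁻¹)
    substrate + target → side product (k3 = 0.255 M⁻¹ min⁻¹)
    2 substrate → homo dimer (k4 = 0.0255 M⁻¹ min⁻¹)
    reagent in the reaction phase + target ⇌ idle adduct, settled at all times (K5 = 1.35 M⁻¹)

substrate 0.40 M; reagent in the second phase 1.60 M; time 12 min; volume of the second phase over the first 1.0

- percent here means substrate units held: one side product or homo dimer counts as two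
- what is said of target includes idle adduct
- where a step has two of a species, its rate is k times that concentration squared, and two are used at each turn
- in the second phase: reagent in the second phase; everything else is in the first
- charges count per volume of the first phase; a concentration in a rate is the amount of a species over the volume of its own phase; every rate counts per litre of the first phase
- run time (flask): 12 min

- alder: doubling the amount of reagent in the second phase, all else as stated
- larch: doubling the transfer coefficient of step 1, all else as stated

* how much target and idle adduct together there is at 12 min, in percent of the substrate charged
* the change that raises the amount of target and idle adduct together at 12 min, in percent of the substrate charged most ("none" if none brings more than 2 percentage points) (alder / larch / none)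
* amount of target and idle adduct together at 12 min, in percent of the substrate charged, after alder

- Fastest is the balance of idle adduct, kept by the scheme itself; next, reagent in the reaction phase has a half-life of 0.27 min against substrate as charged, shorter than the 0.751 min of its transfer, so I treat it as a resting state, its level being feed over removal.
- Substrate is the limiting reagent, charged at less than the reagent, so I write its balance in s, the fraction left; with second-phase reagent held at its charge, the feed is 0.738 min⁻¹ in fractions of the substrate charge, which could deliver a whole charge in 1.35 min, less than 12 min, so I count losses from s of one down to zero.
- Slower still are the side step, with 6.8 min for free target, and the homo dimer, with a first half-life of 49.0 min, both longer than the feed time, so I reckon them as small shares of each unit of substrate used.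
- Dividing the side rate by the target-forming rate, counting two substrate units per side product and summing over s gives two terms: 4.90%, which follows the ratio of the rate constants, and 4.60%, which follows the side rate at charge over the feed.
- Their sum 9.50% is the side loss, the fraction of the substrate charge I expect in side product.
- The same sum for homo dimer gives 0.490% and 0.921%, so I commit to 89.1%; alder halves all these terms and gains 5.5 percentage points, while larch halves the second of each pair and gains 2.8 points, less than alder.
- The forecast says 88%, alder and 94%, on the ground that “The yield is then set purely by selectivity, and target stays constant afterwards.” My 89.1% stands above its 88%.
- The flask gives 87.2%, and 93.0% after alder, which gains 5.8 points against 3.2 points for larch. A run can part from the forecast if a charge is moved: the answer has shifted by 5 points at 0.516 M of substrate, or, with substrate held, at 1.11 M of reagent in the second phase. Side product in the flask reads 10.6% at 12.0 min, which is 1.12 times the side loss. For the neighbour flask with 0.24 M of substrate the side loss is 4.60%, which that factor turns into 5.15%, and that neighbour holds 5.49%.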